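The ratio of reagent charged to reagent left at the moment of looking is the gain through which this flask answers a change of charge.

    reagent + free catalyst + left-handed substrate → free catalyst + left-handed product (k1 = 870 L² mol⁻² s⁻¹)
    2 free catalyst → spent catalyst (k2 = 59 L mol⁻¹ s⁻¹)
    reagent + free catalyst + right-handed substrate → free catalyst + right-handed product (k3 = 390 L² mol⁻² s⁻¹)
    free catalyst ⇌ dormant form (K4 = 0.75, k4 = 0.0039 s⁻¹)

left-handed substrate 0.050 M; reagent 1.10 equiv; free catalyst 0.49 mol%; right-handed substrate 0.050 M

- free catalyst is single-handed; left-handed substrate and right-handed substrate are mirror images of each other, charged as a racemate, each of them at the stated concentration
- a doubled species enters its step squared and goes two at a time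
- charge of left-handed substrate (flask): 0.050 M

- apparent order in reagent when 20 % of the left-handed substrate and right-handed substrate together are converted (percent change of the rate of making left-handed product for one percent more reagent charged)
- apparent order in free catalyst when 20 % of the left-handed substrate and right-handed substrate together are converted (percent change of the rate of making left-handed product for one percent more free catalyst charged)

By my own reckoning, this flask holds less reagent, 0.0550 M, than the 0.100 M of the two substrates together, so the reagent is the limiting reagent. Each productive turn takes one reagent and one substrate, so at 20 % conversion 0.0200 M has gone and 0.0350 M remains. Since that amount gone stays the same at the mark, one percent more charge raises the reagent there by Λ percent, where Λ, the lever, is reagent charged over reagent left at the mark, 1.57.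

With the left-handed step by itself and the catalyst held constant, the substrate at the mark does not move with the reagent charge, so the order in reagent equals Λ and the order in catalyst is one. Adding the right-handed step leaves both numbers in place: the left-handed step runs 2.2 times as fast at the start, this being the selectivity factor, but both substrates fall along the same integral of reagent times catalyst, so their split at the mark ignores the charge.

Adding catalyst loss changes the picture. Free catalyst at 2.45 × 10⁻⁴ M has a first half-life of 0.577 min by pairing, and 0.0200 M takes 0.393 min at the starting rate, so the half-life is too near that time to hold the catalyst constant. The dormant form draws on free catalyst more slowly than pairing does at the start, at 0.23 min⁻¹ against 1.73 min⁻¹ per free catalyst. A flask charged with more reagent reaches the mark sooner, with more catalyst alive, so I commit to an order in reagent above Λ, without a figure.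

The forecast goes further, with 3.1 (2.9 to 3.3) in reagent and 1.15 (1.08 to 1.22) in catalyst, on the ground that “More reagent also reaches conversion sooner”.

The simulation gives 3.1 in reagent and 1.2 in catalyst; of the reagent order, Λ is 1.57 and the remainder is 1.53. The flask with twice the reagent shows 4.99 times the rate of this flask. The same balance leaves that flask 0.0900 M of reagent at the mark, which is Λ plus one, 2.57 times what this flask holds there, and so a factor of 1.94 remains beyond the reagent present.

The rate constants were set for the occasion; the rest is arithmetic.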